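## The problem

Lobophynin B (26) is a cembranoid: a 14-membered carbocycle (C1–C14) fused along C1–C2 to a 2,5-dihydrofuran (O, C2, C1, C15, C16). The ring-fusion alkene C1=C15 is tetrasubstituted, and C15 carries the acetoxymethyl carbon C17. The carbocycle holds two E-trisubstituted alkenes (C3=C4, C11=C12) and a trans-trisubstituted epoxide (C7–C8), so that C2–C13 with its three methyl branches maps onto (2E,6E)-farnesol (1).

There are three stereocentres. C7 and C8 (both R) arise together from one E-alkene and call for reagent control, together with a choice among three similar trisubstituted alkenes. C2 (R) is an ether carbon that is allylic on both sides and lies five bonds from the epoxide across a rigid E-alkene. In an open chain neither element can direct the other; only the conformation of a macrocycle could relay the information, and that cannot be relied on.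

The fragile sites are the epoxide (protic and Lewis acids), the C2–O bond (prone to ionise), the primary allylic acetate, and the E-alkenes, which must not isomerise. The macrocycle must therefore be closed at a bond whose formation leaves no doubt about regiochemistry or alkene geometry.

The feature that opens the structure is C15. It is an alkene carbon flanked by the ring OCH2 (C16) and by C1, which in turn bears the C2 carbinol. This is the pattern left when a C2 hydroxyl adds 5-endo to the terminus of a C1=C15=C16 allene and the C15–metal bond so formed is captured by a one-carbon unit.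

## Retrosynthesis

Cembrane locants are used for all intermediates.

**26 ⇒ 25 ⇒ 24 (functional-group changes at C17).** The allylic acetate is the most labile group and is put on last. Cutting the acetyl C–O bond gives allylic alcohol 25, and raising C17 to the ester level gives methyl ester 24. The skeleton is unchanged. The forward steps need only a 1,2-reduction of a conjugated ester that spares the epoxide, and an acylation.

**24 ⇒ 20 + 21 (O–C16 and C15–C17).** Both bonds at the two "new" carbons of the dihydrofuran are cut at once, giving macrocyclic 2,3-allenol 20 and carbon monoxide 21.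
- The neighbouring cuts (O–C16 or O–C2 alone, i.e. etherification of a diol) would need a stereodefined tetrasubstituted alkene with two differentiated CH2O arms.
- The allene avoids that problem: it is 1,1-disubstituted at C1 and unsubstituted at C16, so it has no geometry and no axial chirality, and its central carbon becomes C15.
- The precursor has one ring, one carbon and one tetrasubstituted alkene fewer.
- The forward reaction must put oxygen on C16 and the metal on C15, must capture the metal with CO before protonolysis, and must leave the epoxide, the C2 centre and both trisubstituted alkenes alone.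

**20 ⇒ 18 (C1–C2).** A 2,3-allenol is the SE2' adduct of a 2-alkynyl metal and an aldehyde, so cutting C1–C2 gives bromo enal 18.
- This is the one ring bond whose formation creates both the carbinol and the allene that the key step consumes.
- The site of C–C formation is fixed by the carbonyl, and no alkene is involved, so no alkene geometry is at stake.
- Closing the ring elsewhere (alkylation at C13–C14, or an alkene-forming closure) would leave the allenol to be built separately.
- The precursor is an open chain.
- The forward reaction must proceed by γ-attack under high dilution. It creates C2 without reagent control, so the (2R)-configured 20 has to be secured by separation.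

**18 ⇒ 17 ⇒ 16 ⇒ 15 ⇒ 12 + 13, and 12 ⇒ 11 ⇒ 8 + 9 (C15–C16 and C13–C14).**
- The aldehyde goes back to allylic alcohol 17 and its PMB ether 16.
- The propargylic bromide goes back to alcohol 15, which is alkyne 12 plus formaldehyde 13.
- Alkyne 12 comes from silylalkyne 11, made by alkylating allylic bromide 8 with lithiated 1-(trimethylsilyl)propyne 9.
- The three-carbon and one-carbon units are commercial, and silicon steers the alkylation to the propargylic carbon.
- The C2 oxygen is carried as a PMB ether. It survives organolithium reagents, and it can be removed oxidatively at neutral pH, which the propargylic bromide and the epoxide both tolerate. Base or fluoride would attack the bromide and acid the epoxide.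

**8 ⇒ 7 ⇒ 6 ⇒ 5 ⇒ 4 ⇒ 3 ⇒ 1 (epoxide and C13 oxygen).**
- Bromide 8 comes from alcohol 7, the deacetylated form of epoxy acetate 6.
- Epoxide 6 comes from triene 5 by Shi epoxidation. In 5 the two outer alkenes each carry an allylic C–O bond (acetate at C13, ether at C2), so the electrophilic dioxirane should choose C7=C8.
- Acetate 5 comes from alcohol 4, the selenium dioxide oxidation product of farnesyl PMB ether 3, itself made from farnesol 1.
- All three methyl-bearing carbons and both E-alkenes are bought with the starting material.

## Roads not taken

**Alternative 1:** The cut is the C3≡C4 bond of cycloalkyne A2. The forward step is ring-closing alkyne metathesis of diyne A1 with Mo(≡C-C6H4-4-OMe)(OSiPh3)3 (hexavalent molybdenum alkylidyne), with loss of 2-butyne. The C4 methyl would then be added by anti hydromethylation, and the dihydrofuran closed afterwards.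
- Merits: the ring closure is among the most dependable for 14-membered rings and raises no geometric question. C2 can be set beforehand by reagent control. The E-geometry of C3=C4 would follow from a trans-hydrometalation.
- Weak points:
  - The methyl has to go to C4, the alkyne carbon distal to the C2 oxygen. Hydroxyl-directed trans-hydrostannation ([Cp*RuCl]4, Bu3SnH) puts tin on the proximal carbon, and the silyl ether in A2 offers no handle for the opposite sense.
  - A1 needs a geometrically pure tetrasubstituted C1=C15 alkene with two distinguishable CH2O arms, which is itself a synthetic problem.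
  - After A2 there remain hydrostannation, methylation, two or three deprotections, an etherification at an ionisable doubly allylic carbinol, and acetylation.
  - The epoxide has to survive all of these.
- Comparison: this road is better in the certainty of the ring closure and in control of C2. The chosen plan offers in return a C4 methyl that is never in question (it comes with 1), the heterocycle and C17 in one operation from 20, and only two steps after the key step.

**Alternative 2:** The cut is the O–C2 bond of dihydrofuran A4, traced back to dienyl oxirane A3. Cu(CF3COCHCOCF3)2 (divalent copper) would shift the oxirane oxygen from C15 to C2. A3 is drawn with the C15 configuration that a suprafacial shift would need.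
- Merits: catalytic and atom-economical. The C2 configuration would derive from an oxirane that a Sharpless-type epoxidation can set by reagent control. The C16 and C17 arms come out differentiated.
- Weak points:
  - The vinyl unit of A3 is part of a diene, so the ionised intermediate is a pentadienyl system. Loss of stereochemical fidelity, attack at C4 and erosion of the C3=C4 geometry are all to be feared.
  - A4 is only the heterocycle with an open C3–C13 chain. The epoxide and the macrocycle (C13–C14) are still to come, and that ring closure is the one Alternative 3 has to face.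
- Comparison: it is better in reagent control of C2. The chosen plan makes the same heterocycle on a finished macrocycle, so nothing difficult remains after it.

**Alternative 3:** The cut is C13–C14. Slow addition of bis(allylic bromide) A5 to Ni(CO)4 (zerovalent nickel) would close the carbocycle to A6, the TBS ether of deacetyl-lobophynin B.
- Merits: it is the most convergent road. A6 is two steps from the target, and the heterocycle and C2 are complete before ring closure, so no stereocentre is made in the macrocyclisation. In stereocontrol at C2 and in convergence it is superior to the chosen plan.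
- Weak points:
  - Allyl–allyl coupling through π-allylnickel species can join either terminus of each allyl unit. Coupling at C15 or C11 would give ring-size and alkene-position isomers.
  - The C11=C12 geometry can be lost by syn/anti equilibration of the π-allyl.
  - Zerovalent nickel may insert into the doubly allylic C2–O bond or the allylic C17–O bond.
  - Ni(CO)4 is volatile and extremely toxic.
  - A5 requires its own enantioselective synthesis of a trisubstituted dihydrofuran.
- Comparison: the chosen plan closes the ring by addition to a carbonyl, which fixes the site of bond formation and leaves both E-alkenes untouched. It pays for this with a C2 centre formed without reagent control, which has to be handled by separation and recycling.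

Key step: step 14

Remarks on the chemistry:
- The target is taken as the (2R,7R,8R)-isomer encoded by its SMILES string.
- C2–C13 are the chain carbons of farnesol (C2 = farnesol C1); C14, C1 and C15 come from 1-(trimethylsilyl)propyne, C16 from formaldehyde and C17 from carbon monoxide.
- Organochromium 19 and organopalladium species 22 and 23 are written without their neutral ligands.

## Route

Step 1
Reactants: 1 (2E,6E)-farnesol
Product: 3 (2E,6E)-farnesyl 4-methoxybenzyl ether, via sodium farnesoxide 2 (not isolated)
Conditions: NaH, THF–DMF, 0 °C; then 4-methoxybenzyl chloride, Bu4NI (cat.), 0 °C → rt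
Reagents that add atoms: 4-methoxybenzyl chloride, COc1ccc(CCl)cc1
Why: Williamson etherification of a primary allylic alkoxide; the PMB ether withstands the organolithium steps and can later be removed oxidatively at neutral pH.

Step 2
Reactants: 3 (2E,6E)-farnesyl 4-methoxybenzyl ether
Product: 4 C13 alcohol (2E,6E,10E)-12-(4-methoxybenzyloxy)-2,6,10-trimethyldodeca-2,6,10-trien-1-ol
Conditions: SeO2 (cat.), t-BuOOH, salicylic acid (cat.), CH2Cl2, 0 °C → rt
Reagents that add atoms: tert-butyl hydroperoxide, CC(C)(C)OO (oxygen passed on by the catalyst SeO2, O=[Se]=O)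
Why: Sharpless-type selenium dioxide allylic oxidation (ene reaction, then [2,3]-sigmatropic shift) should hydroxylate the E-methyl of the terminal, most accessible and most electron-rich alkene, giving the (E)-allylic alcohol; the C3=C4 alkene is deactivated by its allylic ether oxygen.

Step 3
Reactants: 4 C13 alcohol
Product: 5 C13 acetate (2E,6E,10E)-12-(4-methoxybenzyloxy)-2,6,10-trimethyldodeca-2,6,10-trien-1-yl acetate
Conditions: Ac2O, pyridine, DMAP (cat.), CH2Cl2, 0 °C
Reagents that add atoms: acetic anhydride, CC(=O)OC(C)=O
Why: DMAP-catalysed acylation; the allylic ester is installed to lower the nucleophilicity of C11=C12 before the epoxidation.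

Step 4
Reactants: 5 C13 acetate
Product: 6 (7R,8R)-epoxy acetate (2E,6R,7R,10E)-6,7-epoxy-12-(4-methoxybenzyloxy)-2,6,10-trimethyldodeca-2,10-dien-1-yl acetate
Conditions: D-fructose-derived Shi ketone (cat.), KHSO5 (Oxone), K2CO3, Bu4NHSO4, MeCN–CH2(OMe)2 / aq. Na2B4O7–Na2EDTA buffer, 0 °C
Reagents that add atoms: potassium peroxymonosulfate, [K+].[O-]S(=O)(=O)OO (oxygen delivered through the dioxirane of the ketone catalyst)
Why: Shi asymmetric epoxidation; the electrophilic dioxirane should choose C7=C8 because C11=C12 (allylic acetate) and C3=C4 (allylic ether) are inductively deactivated. The spiro transition state of the D-fructose-derived ketone delivers oxygen to the face of an E-trisubstituted alkene that gives the (R,R)-epoxide, which sets C7 and C8 together.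

Step 5
Reactants: 6 (7R,8R)-epoxy acetate
Product: 7 (7R,8R)-epoxy C13 alcohol (2E,6R,7R,10E)-6,7-epoxy-12-(4-methoxybenzyloxy)-2,6,10-trimethyldodeca-2,10-dien-1-ol
Conditions: K2CO3, MeOH, 0 °C
Reagents that add atoms: none
Why: Base-catalysed transesterification of a primary acetate; a trisubstituted epoxide and a PMB ether are inert to cold carbonate in methanol.

Step 6
Reactants: 7 (7R,8R)-epoxy C13 alcohol
Product: 8 (7R,8R)-epoxy C13 allylic bromide
Conditions: CBr4, PPh3, 2,6-lutidine, CH2Cl2, −20 → 0 °C; used without storage
Reagents that add atoms: carbon tetrabromide, BrC(Br)(Br)Br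
Why: Appel bromination by SN2 displacement of the alkoxyphosphonium ion at the primary allylic carbon; the reaction produces no free acid and lutidine buffers any trace, which protects the epoxide.

Step 7
Reactants: 8 (7R,8R)-epoxy C13 allylic bromide; 9 1-(trimethylsilyl)propyne
Product: 11 silylalkyne (C15-SiMe3 / C15≡C1 / C14–C13 chain), via 3-lithio-1-(trimethylsilyl)propyne 10 (not isolated)
Conditions: 9, n-BuLi, THF, −78 °C; then 8, THF, −78 → −30 °C
Reagents that add atoms: none
Why: Alkylation of a silyl-substituted propargyllithium with a primary allylic bromide (SN2), the classical 1,5-enyne construction; silicon directs C–C formation to the propargylic CH2 (C14), and the trisubstituted epoxide and the PMB ether do not react with this organolithium at low temperature.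

Step 8
Reactants: 11 silylalkyne
Product: 12 terminal alkyne (5E,9R,10R,13E)-9,10-epoxy-15-(4-methoxybenzyloxy)-5,9,13-trimethylpentadeca-5,13-dien-1-yne
Conditions: K2CO3, MeOH, rt
Reagents that add atoms: none
Why: Protodesilylation of an alkynylsilane by methoxide attack at silicon; only the C(sp)–Si bond is cleaved.

Step 9
Reactants: 12 terminal alkyne; 13 formaldehyde (as paraformaldehyde)
Product: 15 propargylic alcohol (6E,10R,11R,14E)-10,11-epoxy-16-(4-methoxybenzyloxy)-6,10,14-trimethylhexadeca-6,14-dien-2-yn-1-ol, via lithium acetylide 14 (not isolated)
Conditions: n-BuLi, THF, −78 °C; then (CH2O)n, −78 °C → rt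
Reagents that add atoms: none
Why: Hydroxymethylation of a lithium acetylide by 1,2-addition to formaldehyde installs C16; without a Lewis acid the acetylide does not open the trisubstituted epoxide.

Step 10
Reactants: 15 propargylic alcohol
Product: 16 propargylic bromide (C16–Br, C2–OPMB)
Conditions: CBr4, PPh3, 2,6-lutidine, CH2Cl2, 0 °C
Reagents that add atoms: carbon tetrabromide, BrC(Br)(Br)Br
Why: Appel bromination of a primary propargylic alcohol (SN2); buffered, acid-free conditions spare the epoxide and the PMB ether.

Step 11
Reactants: 16 propargylic bromide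
Product: 17 bromo allylic alcohol (2E,6R,7R,10E)-16-bromo-6,7-epoxy-3,7,11-trimethylhexadeca-2,10-dien-14-yn-1-ol
Conditions: DDQ, CH2Cl2–aq. pH 7 phosphate buffer, 0 °C
Reagents that add atoms: none
Why: Oxidative PMB ether cleavage (hydride abstraction by DDQ, then hydrolysis of the oxocarbenium ion); the neutral two-phase medium avoids the base or fluoride that would displace the propargylic bromide and the acid that would open the epoxide.

Step 12
Reactants: 17 bromo allylic alcohol
Product: 18 bromo enal (2E,6R,7R,10E)-16-bromo-6,7-epoxy-3,7,11-trimethylhexadeca-2,10-dien-14-ynal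
Conditions: MnO2 (activated, excess), CH2Cl2, rt; used directly
Reagents that add atoms: none
Why: Manganese dioxide oxidation of a primary allylic alcohol to the enal; the heterogeneous neutral conditions should keep the C3=C4 E-geometry and leave the bromide and epoxide untouched.

Step 13
Reactants: 18 bromo enal
Product: 20 (2R,7R,8R)-epoxy allenol (14-membered ring; exocyclic C1=C15=C16H2; C2–OH), via propargylchromium dichloride 19 (not isolated)
Conditions: CrCl2 (excess), THF, rt, slow addition of 18 (high dilution); chromatographic separation of the C2 epimers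
Reagents that add atoms: none
Why: Intramolecular Nozaki–Hiyama reaction: CrCl2 turns the propargylic bromide into propargylchromium 19, which adds to the enal through its γ-carbon C1 in a cyclic SE2' transition state (the known course for 3-substituted 2-alkynyl bromides), forming C1–C2, the 14-membered ring and the 1,1-disubstituted allene at once, while the chemoselective organochromium leaves the epoxide and both E-alkenes alone. C2 is created under substrate control only (remote epoxide, ring conformation), so both epimers must be expected; they are diastereomers, and the (2R)-isomer 20 should be obtained pure by chromatography.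

Step 14
Reactants: 20 (2R,7R,8R)-epoxy allenol; 21 carbon monoxide
Product: 24 methyl ester of the lobophynin B skeleton (C17 as CO2Me), via alkenylpalladium chloride 22 (not isolated), via acylpalladium chloride 23 (not isolated)
Conditions: PdCl2(MeCN)2 (cat.), 1,4-benzoquinone, NaOAc, CO (1 atm), MeOH–THF, −20 → 0 °C
Reagents that add atoms: methanol, CO
Why: Divalent palladium binds the terminal C15=C16 π bond of the allene and the C2 hydroxyl adds to C16 anti to the metal, leaving σ-alkenylpalladium 22 at C15 and the C1=C15 alkene inside the new ring. CO inserts into the C15–Pd bond to give acylpalladium 23; methanolysis releases ester 24 and zerovalent palladium, which benzoquinone and the two protons set free return to divalent palladium. The closest known reaction type is the oxypalladation of 2,3-allenols to 2,5-dihydrofurans with capture of the alkenylpalladium, joined to the cyclisation–methoxycarbonylation of unsaturated alcohols under PdCl2(MeCN)2, benzoquinone, CO and methanol. The dihydrofuran closes in a 5-endo mode onto the in-plane π bond of the allene; attack at the central carbon would need a four-membered ring and is not expected. No stereocentre is created: C2 only carries the nucleophile and never becomes part of a π-allyl or cationic species, so its configuration should be retained, and the tetrasubstituted alkene has no geometry to control because both ends lie in rings. The step needs selectivity for the allene over the two trisubstituted alkenes, which bind divalent palladium weakly and have no hydroxyl placed to close a ring onto them. It also needs CO capture ahead of protodepalladation, which the CO atmosphere and the acetate buffer (low acid concentration) should secure. The same buffer and the low temperature protect the epoxide from methanolysis.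

Step 15
Reactants: 24 methyl ester
Product: 25 C17 alcohol (deacetyl-lobophynin B)
Conditions: i-Bu2AlH, CH2Cl2, −78 °C; aq. potassium sodium tartrate
Reagents that add atoms: none
Why: 1,2-Reduction of a conjugated ester by diisobutylaluminium hydride to the allylic alcohol; at −78 °C ester reduction should be much faster than hydride opening of the trisubstituted epoxide.

Step 16
Reactants: 25 C17 alcohol
Product: 26 lobophynin B
Conditions: Ac2O, pyridine, DMAP (cat.), CH2Cl2, 0 °C
Reagents that add atoms: acetic anhydride, CC(=O)OC(C)=O
Why: DMAP-catalysed acylation of a primary allylic alcohol under basic conditions that do not touch the epoxide or the C2–O bond.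

## Compound list

1 | (2E,6E)-farnesol | CC(C)=CCC/C(C)=C/CC/C(C)=C/CO | starting material
2 | sodium (2E,6E)-farnesoxide | CC(C)=CCC/C(C)=C/CC/C(C)=C/C[O-].[Na+] | intermediate (not isolated)
3 | (2E,6E)-farnesyl 4-methoxybenzyl ether | CC(C)=CCC/C(C)=C/CC/C(C)=C/COCc1ccc(OC)cc1 | intermediate
4 | (2E,6E,10E)-12-(4-methoxybenzyloxy)-2,6,10-trimethyldodeca-2,6,10-trien-1-ol (C13 alcohol) | OC/C(C)=C/CC/C(C)=C/CC/C(C)=C/COCc1ccc(OC)cc1 | intermediate
5 | (2E,6E,10E)-12-(4-methoxybenzyloxy)-2,6,10-trimethyldodeca-2,6,10-trien-1-yl acetate (C13 acetate) | CC(=O)OC/C(C)=C/CC/C(C)=C/CC/C(C)=C/COCc1ccc(OC)cc1 | intermediate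
6 | (2E,6R,7R,10E)-6,7-epoxy-12-(4-methoxybenzyloxy)-2,6,10-trimethyldodeca-2,10-dien-1-yl acetate ((7R,8R)-epoxide in cembrane numbering) | CC(=O)OC/C(C)=C/CC[C@@]1(C)O[C@@H]1CC/C(C)=C/COCc2ccc(OC)cc2 | intermediate
7 | (2E,6R,7R,10E)-6,7-epoxy-12-(4-methoxybenzyloxy)-2,6,10-trimethyldodeca-2,10-dien-1-ol | OC/C(C)=C/CC[C@@]1(C)O[C@@H]1CC/C(C)=C/COCc2ccc(OC)cc2 | intermediate
8 | (2E,6R,7R,10E)-1-bromo-6,7-epoxy-12-(4-methoxybenzyloxy)-2,6,10-trimethyldodeca-2,10-diene (C13 allylic bromide) | BrC/C(C)=C/CC[C@@]1(C)O[C@@H]1CC/C(C)=C/COCc2ccc(OC)cc2 | intermediate
9 | 1-(trimethylsilyl)propyne | CC#C[Si](C)(C)C | starting material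
10 | 3-lithio-1-(trimethylsilyl)propyne | [Li]CC#C[Si](C)(C)C | intermediate (not isolated)
11 | trimethyl[(5E,9R,10R,13E)-9,10-epoxy-15-(4-methoxybenzyloxy)-5,9,13-trimethylpentadeca-5,13-dien-1-yn-1-yl]silane | C[Si](C)(C)C#CCC/C(C)=C/CC[C@@]1(C)O[C@@H]1CC/C(C)=C/COCc2ccc(OC)cc2 | intermediate
12 | (5E,9R,10R,13E)-9,10-epoxy-15-(4-methoxybenzyloxy)-5,9,13-trimethylpentadeca-5,13-dien-1-yne | C#CCC/C(C)=C/CC[C@@]1(C)O[C@@H]1CC/C(C)=C/COCc2ccc(OC)cc2 | intermediate
13 | formaldehyde (used as paraformaldehyde) | C=O | starting material
14 | lithium acetylide of 12 | [Li]C#CCC/C(C)=C/CC[C@@]1(C)O[C@@H]1CC/C(C)=C/COCc2ccc(OC)cc2 | intermediate (not isolated)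
15 | (6E,10R,11R,14E)-10,11-epoxy-16-(4-methoxybenzyloxy)-6,10,14-trimethylhexadeca-6,14-dien-2-yn-1-ol | OCC#CCC/C(C)=C/CC[C@@]1(C)O[C@@H]1CC/C(C)=C/COCc2ccc(OC)cc2 | intermediate
16 | (6E,10R,11R,14E)-1-bromo-10,11-epoxy-16-(4-methoxybenzyloxy)-6,10,14-trimethylhexadeca-6,14-dien-2-yne | BrCC#CCC/C(C)=C/CC[C@@]1(C)O[C@@H]1CC/C(C)=C/COCc2ccc(OC)cc2 | intermediate
17 | (2E,6R,7R,10E)-16-bromo-6,7-epoxy-3,7,11-trimethylhexadeca-2,10-dien-14-yn-1-ol | BrCC#CCC/C(C)=C/CC[C@@]1(C)O[C@@H]1CC/C(C)=C/CO | intermediate
18 | (2E,6R,7R,10E)-16-bromo-6,7-epoxy-3,7,11-trimethylhexadeca-2,10-dien-14-ynal | BrCC#CCC/C(C)=C/CC[C@@]1(C)O[C@@H]1CC/C(C)=C/C=O | intermediate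
19 | propargylchromium dichloride derived from 18 (C16–CrCl2, trivalent chromium) | Cl[Cr](Cl)CC#CCC/C(C)=C/CC[C@@]1(C)O[C@@H]1CC/C(C)=C/C=O | intermediate (not isolated)
20 | (2R,7R,8R)-epoxy allenol: 14-membered carbocycle C1–C14 with exocyclic vinylidene C1=C15=C16H2, C2–OH, (3E)- and (11E)-alkenes carrying the C4 and C12 methyls, 7,8-epoxide carrying the C8 methyl | C=C=C1CC/C(C)=C/CC[C@@]2(C)O[C@@H]2CC/C(C)=C/[C@H]1O | intermediate
21 | carbon monoxide | [C-]#[O+] | starting material
22 | C15 alkenylpalladium chloride of the closed dihydrofuran (divalent palladium) | Cl[Pd]C1=C2CC/C(C)=C/CC[C@@]3(C)O[C@@H]3CC/C(C)=C/[C@H]2OC1 | intermediate (not isolated)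
23 | C17 acylpalladium chloride (divalent palladium) | Cl[Pd]C(=O)C1=C2CC/C(C)=C/CC[C@@]3(C)O[C@@H]3CC/C(C)=C/[C@H]2OC1 | intermediate (not isolated)
24 | (2R,7R,8R)-methyl ester: lobophynin B skeleton with C17 as CO2Me on C15 of the 2,5-dihydrofuran | COC(=O)C1=C2CC/C(C)=C/CC[C@@]3(C)O[C@@H]3CC/C(C)=C/[C@H]2OC1 | intermediate
25 | (2R,7R,8R)-C17 alcohol (deacetyl-lobophynin B) | OCC1=C2CC/C(C)=C/CC[C@@]3(C)O[C@@H]3CC/C(C)=C/[C@H]2OC1 | intermediate
26 | lobophynin B | CC(=O)OCC1=C2CC/C(C)=C/CC[C@@]3(C)O[C@@H]3CC/C(C)=C/[C@H]2OC1 | target

## Step count and risks

Total: 16 steps. Longest linear sequence: 16 steps, from farnesol 1.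

**Step 14 (key step).**
- What may go wrong: protonolysis of the C15–palladium bond before CO insertion, which would close the ring without C17; acid- or Lewis-acid-induced methanolysis of the epoxide; precipitation of palladium metal if reoxidation lags.
- Fallback: the route is left at allenol 20. Cationic monovalent gold (Ph3PAuCl/AgBF4) with N-iodosuccinimide should give the same 5-endo ring closure with iodine capturing the alkenyl–gold bond, leading to the 15-iodo-2,5-dihydrofuran F1. Carbonylation of this alkenyl iodide with Pd(PPh3)4 (zerovalent palladium), CO, methanol and triethylamine rejoins the route at ester 24. The one-carbon capture is thus moved from an oxidative palladium cycle to a separate cross-coupling.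

**Step 13.**
- What may go wrong: poor facial selectivity at the C2 aldehyde, so that much of the material ends up with the wrong C2 configuration; competing α-attack giving a ring-enlarged homopropargylic closure; intermolecular coupling; opening of the epoxide by the trivalent chromium salts formed.
- Fallback for the stereochemical problem: the same ring closure of bromo enal 18 also gives the (2S)-epimer of the allenol F2. Mitsunobu inversion (PPh3, diisopropyl azodicarboxylate, 4-nitrobenzoic acid) should convert it into the (2R)-4-nitrobenzoate F3, and methanolysis (K2CO3, MeOH) returns it to allenol 20. Selectivity is thereby replaced by stereochemical correction.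

**Step 4.**
- What may go wrong: incomplete regioselection, with competing epoxidation at C3=C4, whose allylic ether deactivates less than an ester; over-oxidation to bis-epoxides; loss of enantioselectivity if the ketone catalyst decomposes.
- Fallback: both outer alkenes carry esters during the epoxidation, and the ends are told apart afterwards.
  - Farnesol 1 is acetylated to farnesyl acetate F4.
  - Oxidation (SeO2, t-BuOOH) gives 12-hydroxyfarnesyl acetate F5.
  - Pivaloylation gives acetate pivalate F6.
  - Shi epoxidation gives the (7R,8R)-epoxy diester F7.
  - Selective methanolysis of the acetate (K2CO3, MeOH, 0 °C) gives epoxy pivalate alcohol F8.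
  - NaH and 4-methoxybenzyl bromide give PMB ether pivalate F9.
  - NaOMe in methanol removes the pivalate and rejoins the route at epoxy alcohol 7.

**Step 2.**
- What may go wrong: low conversion, over-oxidation to the aldehyde level, and competing oxidation at internal allylic methylene groups.
- Fallback: degradation and re-olefination from PMB ether 3.
  - N-bromosuccinimide in aqueous THF gives the terminal bromohydrin F10.
  - K2CO3 in methanol gives the terminal epoxide F11.
  - H5IO6 cleaves this to the trisnor aldehyde F12.
  - The stabilised ylide Ph3P=C(CH3)CO2Et gives the (E)-enoate F13.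
  - Reduction with i-Bu2AlH rejoins the route at alcohol 4.

## Further compounds

F1 | step 14 | (2R,7R,8R)-15-iodo-2,5-dihydrofuran macrocycle (iodine in place of C17) | IC1=C2CC/C(C)=C/CC[C@@]3(C)O[C@@H]3CC/C(C)=C/[C@H]2OC1
F2 | step 13 | (2S,7R,8R)-epoxy allenol (C2 epimer of 20) | C=C=C1CC/C(C)=C/CC[C@@]2(C)O[C@@H]2CC/C(C)=C/[C@@H]1O
F3 | step 13 | (2R,7R,8R)-epoxy allenyl 4-nitrobenzoate | C=C=C1CC/C(C)=C/CC[C@@]2(C)O[C@@H]2CC/C(C)=C/[C@H]1OC(=O)c3ccc(cc3)[N+](=O)[O-]
F4 | step 4 | (2E,6E)-farnesyl acetate | CC(C)=CCC/C(C)=C/CC/C(C)=C/COC(C)=O
F5 | step 4 | (2E,6E,10E)-12-hydroxyfarnesyl acetate | OC/C(C)=C/CC/C(C)=C/CC/C(C)=C/COC(C)=O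
F6 | step 4 | (2E,6E,10E)-12-acetoxy-2,6,10-trimethyldodeca-2,6,10-trien-1-yl pivalate (C2 acetate, C13 pivalate) | CC(C)(C)C(=O)OC/C(C)=C/CC/C(C)=C/CC/C(C)=C/COC(C)=O
F7 | step 4 | (7R,8R)-epoxide of F6 | CC(C)(C)C(=O)OC/C(C)=C/CC[C@@]1(C)O[C@@H]1CC/C(C)=C/COC(C)=O
F8 | step 4 | (7R,8R)-epoxy C13 pivalate with free C2 alcohol | CC(C)(C)C(=O)OC/C(C)=C/CC[C@@]1(C)O[C@@H]1CC/C(C)=C/CO
F9 | step 4 | (7R,8R)-epoxy C13 pivalate C2 PMB ether | CC(C)(C)C(=O)OC/C(C)=C/CC[C@@]1(C)O[C@@H]1CC/C(C)=C/COCc2ccc(OC)cc2
F10 | step 2 | terminal bromohydrin of 3 (racemic at the CHBr carbon) | CC(C)(O)C(Br)CC/C(C)=C/CC/C(C)=C/COCc1ccc(OC)cc1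
F11 | step 2 | terminal epoxide of 3 (racemic) | CC1(C)OC1CC/C(C)=C/CC/C(C)=C/COCc2ccc(OC)cc2
F12 | step 2 | (4E,8E)-10-(4-methoxybenzyloxy)-4,8-dimethyldeca-4,8-dienal | O=CCC/C(C)=C/CC/C(C)=C/COCc1ccc(OC)cc1
F13 | step 2 | ethyl (2E,6E,10E)-12-(4-methoxybenzyloxy)-2,6,10-trimethyldodeca-2,6,10-trienoate | CCOC(=O)/C(C)=C/CC/C(C)=C/CC/C(C)=C/COCc1ccc(OC)cc1
A1 | alternative 1 | open-chain bis(methyl-capped) diyne with C2–OTES, 7,8-epoxide, C11=C12 and the tetrasubstituted C1=C15 alkene carrying CH2OPMB and CH2OTBS | CC#CCC[C@H]1O[C@]1(C)CC/C=C(\C)CC/C(=C(/COCc2ccc(OC)cc2)CO[Si](C)(C)C(C)(C)C)[C@@H](C#CC)O[Si](CC)(CC)CC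
A2 | alternative 1 | 14-membered cycloalkyne (C3≡C4) with epoxide, C11=C12 and tetrasubstituted alkene in place | CC[Si](CC)(CC)O[C@@H]1C#CCC[C@H]2O[C@]2(C)CC/C=C(\C)CC/C1=C(/COCc3ccc(OC)cc3)CO[Si](C)(C)C(C)(C)C
A3 | alternative 2 | dienyl oxirane (C15–C16 oxirane carrying CH2OTBDPS, attached to the (1E,3E)-diene with CH2OTBS on C1 and the open C5–C13 chain) | CC(C)(C)[Si](c1ccccc1)(c1ccccc1)OC[C@@]2(CO2)/C(CO[Si](C)(C)C(C)(C)C)=C/C=C(\C)CC/C=C(\C)CC/C=C(\C)CO[Si](C)(C)C(C)(C)C
A4 | alternative 2 | 2,5-dihydrofuran with the C2 stereocentre and the open C3–C13 chain | CC(C)(C)[Si](c1ccccc1)(c1ccccc1)OCC2=C(CO[Si](C)(C)C(C)(C)C)[C@@H](/C=C(\C)CC/C=C(\C)CC/C=C(\C)CO[Si](C)(C)C(C)(C)C)OC2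
A5 | alternative 3 | open-chain bis(allylic bromide) (C13–Br and C14–Br) with the dihydrofuran, the C17 TBS ether and the 7,8-epoxide in place | BrCC1=C(CO[Si](C)(C)C(C)(C)C)CO[C@@H]1/C=C(\C)CC[C@H]2O[C@]2(C)CC/C=C(\C)CBr
A6 | alternative 3 | lobophynin B skeleton with a C17 TBS ether in place of the acetate | CC(C)(C)[Si](C)(C)OCC1=C2CC/C(C)=C/CC[C@@]3(C)O[C@@H]3CC/C(C)=C/[C@H]2OC1
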